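**Strategy.** The seven-membered ring (C1, C5–C10; daucane numbering) is seen as the Cope product of a cis-1,2-divinylcyclopropane: in a bicyclo[3.1.0]hexane, C1, C5 and C10 form the three-membered ring, C5 carries a 1-methoxyvinyl group (C6=C7) and C10 an (E)-propenyl group (C9=C8). Methylenation of a C5 ester creates this precursor, which rearranges at once: the C5–C10 bond is traded for C7–C8, the cycloheptadiene closes, the quaternary C1 stereocentre is carried over, C8 is set, and a C6 enol ether and a C9=C10 alkene remain as handles for every oxygen of the larger ring. The precursor arises from an asymmetric vinylogous aldol and an intramolecular carbenoid cyclopropanation.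

Key step: step 7

Remark (numbering): atoms are numbered as in daucane (C1 angular carbon with CH3; C2, C3; C4 carbinol carbon with isopropyl; C5 ring-fusion CH; C6, C7; C8 with CH3; C9; C10); α/β are relative only, β being the face of the C1 methyl, and the SMILES strings fix the absolute configuration.

Remark (assumption): (S)-BINOL is taken to give the (5S)-aldol 5; if the sense of induction proved opposite, (R)-BINOL would be used.

**Step 1**
Reactants: 1 (E)-but-2-enal; 2 2-(triphenylphosphoranylidene)propanal
Product: 3 (2E,4E)-2-methylhexa-2,4-dienal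
Conditions: PhMe, 80 °C
Reagents that add atoms: none
Why: Wittig olefination with a stabilised formyl ylide should give the E trisubstituted alkene, with the E geometry of the enal retained.

**Step 2**
Reactants: 3 (2E,4E)-2-methylhexa-2,4-dienal; 4 1-methoxy-1,3-bis(trimethylsilyloxy)buta-1,3-diene
Product: 5 methyl (5S,6E,8E)-5-hydroxy-6-methyl-3-oxodeca-6,8-dienoate
Conditions: Ti(OiPr)4 (10 mol %), (S)-BINOL (10 mol %), 4 Å MS, THF, −78 °C to rt; then TFA, THF–H2O, 0 °C
Reagents that add atoms: none
Why: Titanium–BINOL-catalysed vinylogous Mukaiyama aldol, in which the bis-silyl dienolate attacks through its terminal carbon and the chiral Lewis acid selects the aldehyde face, setting C2 of the target.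

**Step 3**
Reactants: 5 methyl (5S,6E,8E)-5-hydroxy-6-methyl-3-oxodeca-6,8-dienoate
Product: 6 methyl (5S,6E,8E)-5-(tert-butyldimethylsilyloxy)-6-methyl-3-oxodeca-6,8-dienoate
Conditions: TBSCl, imidazole, DMF, rt
Reagents that add atoms: tert-butyldimethylsilyl chloride, CC(C)(C)[Si](C)(C)Cl
Why: Silylation of the secondary alcohol prevents O–H insertion of the later carbenoid and provides the bulky group that steers steps 5 and 8.

**Step 4**
Reactants: 6 silyl ether β-keto ester
Product: 7 methyl (5S,6E,8E)-5-(tert-butyldimethylsilyloxy)-2-diazo-6-methyl-3-oxodeca-6,8-dienoate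
Conditions: p-ABSA, Et3N, MeCN, 0 °C to rt
Reagents that add atoms: 4-acetamidobenzenesulfonyl azide, CC(=O)Nc1ccc(cc1)S(=O)(=O)N=[N+]=[N-]
Why: Regitz diazo transfer to the doubly activated methylene of the β-keto ester; the stereocentre is not involved.

**Step 5**
Reactants: 7 diazo β-keto ester
Product: 8 methyl 4-(tert-butyldimethylsilyloxy)-5-methyl-2-oxo-6-[(E)-prop-1-enyl]bicyclo[3.1.0]hexane-1-carboxylate (silyloxy cis to the cyclopropane carbon C10; propenyl exo)
Conditions: Rh2(OAc)4 (1 mol %), CH2Cl2, 40 °C, slow addition of 7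
Reagents that add atoms: none
Why: Rhodium-carbenoid intramolecular cyclopropanation of the proximal trisubstituted alkene (five-membered ring formation) is stereospecific, so the E alkene places the propenyl group exo and cis to the ester; the C2 stereocentre should direct the face because allylic 1,2-strain keeps C2–H eclipsed with the vinylic methyl and turns the silyloxy group to the side that ends cis to C10, fixing C1, C5 and C10.

**Step 6**
Reactants: 8 bicyclic keto ester
Product: 9 tertiary alcohol (C4 now C(OH)(iPr); ester kept)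
Conditions: iPrMgCl·LiCl, LaCl3·2LiCl, THF, −20 to 0 °C; NH4Cl (aq)
Reagents that add atoms: isopropylmagnesium chloride, CC(C)[Mg]Cl
Why: Lanthanum-promoted 1,2-addition of the Grignard reagent to the hindered ketone (ester untouched, enolisation suppressed) should occur anti to the cyclopropane; the C4 configuration is erased in step 7.

**Step 7**
Reactants: 9 tertiary alcohol ester
Product: 12 2α-silyloxy-dauca-4,9-dien-6-one, via cis-divinylcyclopropane 10 (not isolated), via methyl enol ether 11 (not isolated)
Conditions: Cp2TiMe2 (4 equiv), PhMe, 75 °C, dark; then 1 M HCl, THF, 0 °C to rt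
Reagents that add atoms: dimethyltitanocene Cp2TiMe2, C[Ti](C)(C1C=CC=C1)C1C=CC=C1; water, O
Why: On heating, Cp2TiMe2 releases Cp2Ti=CH2, which turns the ester carbonyl into a 1-methoxyvinyl group by [2+2] cycloaddition and cycloreversion (Petasis methylenation) and so gives the cis-1,2-divinylcyclopropane 10. Compound 10 should undergo a concerted [3,3] sigmatropic (Cope) rearrangement through a boat-shaped six-centre transition state in which the strained C5–C10 bond breaks while C7–C8 forms; the closest known reaction type is the 2-alkoxy- or 2-siloxy-divinylcyclopropane to cycloheptadiene rearrangement of enol ethers made from cis-2-vinylcyclopropyl carbonyl compounds. The seven-membered ring closes by this pericyclic ring expansion of the three-membered ring (outside Baldwin's classification), driven by release of cyclopropane strain, and the five-membered ring is carried over unchanged. The only new stereocentre, C8, is set by the E geometry of the propenyl group in the boat transition state, which puts the C8 methyl trans to the C1 methyl and H8 on the β-face, and C1 keeps its configuration because none of its bonds is broken. The step needs the two vinyl groups cis, which the exo propenyl group and the bridgehead ester of 8 secure, and it needs the Cope to outrun the homo-1,5-hydrogen shift of the syn methyl group, which the enol ether and the moderate temperature should favour. Aqueous acid then ionises the tertiary allylic alcohol of 11, water adds at C6 and methanol leaves (Stork–Danheiser-type transposition), giving enone 12.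

**Step 8**
Reactants: 12 dienone
Product: 13 4β,5β-epoxy-2α-silyloxy-dauc-9-en-6-one
Conditions: tBuOOH (decane), DBU, CH2Cl2, 0 °C to rt
Reagents that add atoms: tert-butyl hydroperoxide, CC(C)(C)OO
Why: Weitz–Scheffer nucleophilic epoxidation, in which the peroxide anion should add to C4 from the β-face because, with the C2 silyloxy group pseudo-equatorial, the C1–C10 bond is pseudo-axial on the α-face beside the silyloxy group, and the enolate then closes the epoxide on the same face, setting the C4–O bond β; the isolated C9=C10 alkene is inert to this oxidant.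

**Step 9**
Reactants: 13 epoxy ketone
Product: 14 4β-hydroxy-2α-silyloxy-5αH-dauc-9-en-6-one
Conditions: SmI2 (2.5 equiv), THF–MeOH, −78 °C; then DBU (0.2 equiv), PhMe, rt
Reagents that add atoms: none
Why: SmI2 reduction to the ketyl expels the α-oxygen (reductive cleavage of an α,β-epoxy ketone) without touching the C4–O bond, and protonation of the samarium enolate followed by base equilibration of the epimerisable C5 should give the trans-fused ketone, in which the C5–C6 bond is anti to the isopropyl group and cis to the hydroxyl (H5 α).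

**Step 10**
Reactants: 14 β-hydroxy ketone silyl ether
Product: 15 2α,4β-dihydroxy-5αH-dauc-9-en-6-one
Conditions: HF·pyridine, pyridine, THF, 0 °C to rt
Reagents that add atoms: none
Why: Fluoride cleaves the secondary silyl ether under buffered, mildly acidic conditions that spare the β-hydroxy ketone.

**Step 11**
Reactants: 15 diol ketone
Product: 16 9α,10α-epoxy-2α,4β-dihydroxy-5αH-daucan-6-one
Conditions: VO(acac)2 (5 mol %), tBuOOH, CH2Cl2, rt
Reagents that add atoms: tert-butyl hydroperoxide, CC(C)(C)OO
Why: Vanadium-catalysed hydroxyl-directed epoxidation, in which the homoallylic C2 hydroxyl, lying on the α-side of C10, binds the vanadium alkylperoxide and delivers oxygen to the α-face of C9=C10, the only alkene present.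

**Step 12**
Reactants: 16 epoxide
Product: 19 2α,4β,10α-trihydroxy-5αH-dauc-8-en-6-one, via hydroxy selenide 17 (not isolated), via selenoxide 18 (not isolated)
Conditions: PhSeH, Cs2CO3 (0.2 equiv), EtOH, 40 °C; concentrate; mCPBA (1.05 equiv), CH2Cl2, −78 °C; then iPr2NH, −78 °C to rt
Reagents that add atoms: none
Why: Sharpless–Lauer-type conversion of an epoxide to an allylic alcohol, in which benzeneselenolate opens the epoxide at the less hindered C9 (C10 is neopentyl) with inversion, placing selenium on the β-face, and the selenoxide undergoes syn-elimination with the β-oriented H8 set in step 7, away from the carbinol carbon, to give the C8=C9 alkene and the 10α-alcohol.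

**Step 13**
Reactants: 19 triol ketone
Product: 20 2α,10α-diacetoxy-4β-hydroxy-5αH-dauc-8-en-6-one
Conditions: Ac2O, pyridine, DMAP (cat.), CH2Cl2, 0 °C to rt
Reagents that add atoms: acetic anhydride, CC(=O)OC(C)=O
Why: DMAP-catalysed acetylation of the two secondary alcohols, with the tertiary C4 hydroxyl left free under these mild conditions; the reaction is kept cold and short so that the β,γ-unsaturated ketone does not move into conjugation.

**Step 14**
Reactants: 20 diacetate ketone
Product: 21 2α,10α-diacetoxy-5αH-dauc-8-ene-4β,6α-diol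
Conditions: Me4NBH(OAc)3, MeCN–AcOH, −30 °C
Reagents that add atoms: none
Why: Evans–Saksena reduction, in which the tertiary C4 hydroxyl exchanges onto boron and delivers hydride intramolecularly to the β-face of the C6 ketone (C4 and its oxygen sit on the β-side of C6), giving the 6α-alcohol anti to the 4β-hydroxyl while the acetates and the alkene are untouched.

**Step 15**
Reactants: 21 homoallylic alcohol
Product: 22 2α,10α-diacetoxy-8α,9α-epoxy-5αH-daucane-4β,6α-diol
Conditions: VO(acac)2 (5 mol %), tBuOOH, CH2Cl2, 0 °C to rt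
Reagents that add atoms: tert-butyl hydroperoxide, CC(C)(C)OO
Why: Hydroxyl-directed epoxidation by the homoallylic 6α-hydroxyl should place the epoxide oxygen on the α-face of the trisubstituted C8=C9 alkene, cis to the 10α-acetoxy group, setting C8 and C9.

**Step 16**
Reactants: 22 epoxy diol; 23 angelic acid
Product: 25 2α,10α-diacetoxy-6α-angeloyloxy-8α,9α-epoxy-5αH-daucan-4β-ol (CNP0170993.1), via mixed anhydride 24 (not isolated)
Conditions: 23, 2,4,6-trichlorobenzoyl chloride, Et3N, PhMe, rt; then 22, PhMe, 80 °C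
Reagents that add atoms: none
Why: Yamaguchi esterification through mixed anhydride 24 without DMAP, conditions chosen because they acylate hindered secondary alcohols with angelic acid without Z to E isomerisation; the tertiary C4 hydroxyl does not react.

**Compound list**

1 | (E)-but-2-enal (crotonaldehyde) | C/C=C/C=O | starting material
2 | 2-(triphenylphosphoranylidene)propanal | CC(C=O)=P(c1ccccc1)(c1ccccc1)c1ccccc1 | starting material
3 | (2E,4E)-2-methylhexa-2,4-dienal | O=C/C(C)=C/C=C/C | intermediate
4 | 1-methoxy-1,3-bis(trimethylsilyloxy)buta-1,3-diene | C=C(O[Si](C)(C)C)C=C(OC)O[Si](C)(C)C | starting material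
5 | methyl (5S,6E,8E)-5-hydroxy-6-methyl-3-oxodeca-6,8-dienoate | COC(=O)CC(=O)C[C@H](O)/C(C)=C/C=C/C | intermediate
6 | methyl (5S,6E,8E)-5-(tert-butyldimethylsilyloxy)-6-methyl-3-oxodeca-6,8-dienoate | COC(=O)CC(=O)C[C@H](O[Si](C)(C)C(C)(C)C)/C(C)=C/C=C/C | intermediate
7 | methyl (5S,6E,8E)-5-(tert-butyldimethylsilyloxy)-2-diazo-6-methyl-3-oxodeca-6,8-dienoate | COC(=O)C(=[N+]=[N-])C(=O)C[C@H](O[Si](C)(C)C(C)(C)C)/C(C)=C/C=C/C | intermediate
8 | methyl 4-(tert-butyldimethylsilyloxy)-5-methyl-2-oxo-6-[(E)-prop-1-enyl]bicyclo[3.1.0]hexane-1-carboxylate; silyloxy cis to the cyclopropane CH (C10), propenyl exo and cis to ester and bridgehead methyl | COC(=O)[C@@]12C(=O)C[C@H](O[Si](C)(C)C(C)(C)C)[C@]1(C)[C@H]2/C=C/C | intermediate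
9 | as 8 with the ketone converted to C(OH)(isopropyl), isopropyl anti to the cyclopropane (configuration inconsequential) | COC(=O)[C@@]12[C@@](O)(C(C)C)C[C@H](O[Si](C)(C)C(C)(C)C)[C@]1(C)[C@H]2/C=C/C | intermediate
10 | as 9 with the ester replaced by a 1-methoxyvinyl group (cis-1,2-divinylcyclopropane) | C=C(OC)[C@@]12[C@@](O)(C(C)C)C[C@H](O[Si](C)(C)C(C)(C)C)[C@]1(C)[C@H]2/C=C/C | intermediate (not isolated)
11 | 6-methoxy-2α-(tert-butyldimethylsilyloxy)dauca-5,9-dien-4-ol (8-methyl α, H8 β) | COC1=C2[C@@](O)(C(C)C)C[C@H](O[Si](C)(C)C(C)(C)C)[C@]2(C)C=C[C@H](C)C1 | intermediate (not isolated)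
12 | 2α-(tert-butyldimethylsilyloxy)dauca-4,9-dien-6-one (8-methyl α) | O=C1C[C@@H](C)C=C[C@@]2(C)[C@@H](O[Si](C)(C)C(C)(C)C)CC(C(C)C)=C12 | intermediate
13 | 4β,5β-epoxy-2α-(tert-butyldimethylsilyloxy)dauc-9-en-6-one | O=C1C[C@@H](C)C=C[C@@]2(C)[C@@H](O[Si](C)(C)C(C)(C)C)C[C@]3(C(C)C)O[C@]123 | intermediate
14 | 4β-hydroxy-2α-(tert-butyldimethylsilyloxy)-5αH-dauc-9-en-6-one (trans-fused) | O=C1C[C@@H](C)C=C[C@@]2(C)[C@@H](O[Si](C)(C)C(C)(C)C)C[C@@](O)(C(C)C)[C@H]12 | intermediate
15 | 2α,4β-dihydroxy-5αH-dauc-9-en-6-one | O=C1C[C@@H](C)C=C[C@@]2(C)[C@@H](O)C[C@@](O)(C(C)C)[C@H]12 | intermediate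
16 | 9α,10α-epoxy-2α,4β-dihydroxy-5αH-daucan-6-one (8-methyl α) | O=C1C[C@@H](C)[C@H]3O[C@H]3[C@@]2(C)[C@@H](O)C[C@@](O)(C(C)C)[C@H]12 | intermediate
17 | 9β-phenylselanyl-2α,4β,10α-trihydroxy-5αH-daucan-6-one | O=C1C[C@@H](C)[C@H]([Se]c3ccccc3)[C@@H](O)[C@@]2(C)[C@@H](O)C[C@@](O)(C(C)C)[C@H]12 | intermediate (not isolated)
18 | selenoxide of 17 (configuration at selenium undefined) | O=C1C[C@@H](C)[C@H]([Se](=O)c3ccccc3)[C@@H](O)[C@@]2(C)[C@@H](O)C[C@@](O)(C(C)C)[C@H]12 | intermediate (not isolated)
19 | 2α,4β,10α-trihydroxy-5αH-dauc-8-en-6-one | O=C1CC(C)=C[C@@H](O)[C@@]2(C)[C@@H](O)C[C@@](O)(C(C)C)[C@H]12 | intermediate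
20 | 2α,10α-diacetoxy-4β-hydroxy-5αH-dauc-8-en-6-one | O=C1CC(C)=C[C@@H](OC(C)=O)[C@@]2(C)[C@@H](OC(C)=O)C[C@@](O)(C(C)C)[C@H]12 | intermediate
21 | 2α,10α-diacetoxy-5αH-dauc-8-ene-4β,6α-diol | O[C@H]1CC(C)=C[C@@H](OC(C)=O)[C@@]2(C)[C@@H](OC(C)=O)C[C@@](O)(C(C)C)[C@H]12 | intermediate
22 | 2α,10α-diacetoxy-8α,9α-epoxy-5αH-daucane-4β,6α-diol | O[C@H]1C[C@@]2(C)O[C@H]2[C@@H](OC(C)=O)[C@@]2(C)[C@@H](OC(C)=O)C[C@@](O)(C(C)C)[C@H]12 | intermediate
23 | angelic acid, (Z)-2-methylbut-2-enoic acid | C/C=C(/C)C(=O)O | starting material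
24 | angelic 2,4,6-trichlorobenzoic anhydride | C/C=C(/C)C(=O)OC(=O)c1c(Cl)cc(Cl)cc1Cl | intermediate (not isolated)
25 | 2α,10α-diacetoxy-6α-angeloyloxy-8α,9α-epoxy-5αH-daucan-4β-ol (CNP0170993.1) | C/C=C(/C)C(=O)O[C@H]1C[C@@]2(C)O[C@H]2[C@@H](OC(C)=O)[C@@]2(C)[C@@H](OC(C)=O)C[C@@](O)(C(C)C)[C@H]12 | target

**Step count.** 16 steps in total; the longest linear sequence is 16 steps (1 to 25).

**Steps most likely to fail**

Step 7 (key step). The ester sits on a fully substituted cyclopropane carbon next to a tertiary carbinol, so methylenation may stall or the titanium carbene may be consumed by the free hydroxyl, and the divinylcyclopropane then never forms. The fallback sets out from 9 and returns at 12. LiAlH4 reduction of the ester would give the primary alcohol, diol F1. Dess–Martin oxidation would give the cyclopropanecarbaldehyde F2, used at once because cis-2-vinylcyclopropanecarbaldehydes equilibrate with dihydrooxepines. Wittig methylenation with Ph3P=CH2 would give the plain divinylcyclopropane F3, whose Cope rearrangement near room temperature should give the dienol F4. Babler–Dauben oxidative transposition of the tertiary allylic alcohol with pyridinium chlorochromate, C5H5NH[CrO3Cl], would move oxygen from C4 to C6 and give enone 12.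

Step 8. The peroxide anion may fail to add to the fully substituted, isopropyl-bearing β-carbon, may add from the α-face, or the base may trigger vinylogous loss of the silyloxy group. The fallback sets out from 12 and returns at 13. Reagent-controlled CBS reduction with (S)-Me-CBS and BH3·SMe2 would give the 6β-allylic alcohol F5. Hydroxyl-directed epoxidation with VO(acac)2 and tBuOOH would deliver oxygen to the tetrasubstituted C4=C5 alkene syn to that hydroxyl and give the 4β,5β-epoxy alcohol F6. Dess–Martin oxidation would return epoxy ketone 13.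

Step 5. The carbenoid may add with poor or reversed facial selectivity relative to the C2 silyloxy group, so that the silyloxy group ends trans to the cyclopropane. The fallback sets out from 3 and 4 and returns at 12, using that opposite preference and inverting C2 later.
- The aldol with (R)-BINOL would give the (5R)-hydroxy keto ester F7; silylation the ether F8; diazo transfer the diazo ester F9.
- Cyclopropanation would then give the bicycle F10, with the natural C1, C5 and C10 configuration and a 2β-silyloxy group.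
- Isopropyl addition would give the carbinol F11; Petasis methylenation would give the divinylcyclopropane F12, Cope rearrangement the enol ether F13, and acid the 2β-silyloxy dienone F14.
- HF·pyridine would give the 2β-alcohol F15. Mitsunobu reaction (4-nitrobenzoic acid, DIAD, PPh3) would invert the neopentyl carbinol to the 2α-nitrobenzoate F16.
- K2CO3 in MeOH would give the 2α-alcohol F17, and TBSOTf with 2,6-lutidine would return 12.

**Further compounds**

F1 | step 7 | as 9 with the ester reduced to CH2OH | OC[C@@]12[C@@](O)(C(C)C)C[C@H](O[Si](C)(C)C(C)(C)C)[C@]1(C)[C@H]2/C=C/C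
F2 | step 7 | as 9 with the ester replaced by CHO | O=C[C@@]12[C@@](O)(C(C)C)C[C@H](O[Si](C)(C)C(C)(C)C)[C@]1(C)[C@H]2/C=C/C
F3 | step 7 | as 9 with the ester replaced by vinyl (cis-divinylcyclopropane) | C=C[C@@]12[C@@](O)(C(C)C)C[C@H](O[Si](C)(C)C(C)(C)C)[C@]1(C)[C@H]2/C=C/C
F4 | step 7 | 2α-(tert-butyldimethylsilyloxy)dauca-5,9-dien-4-ol (8-methyl α) | C1=C2[C@@](O)(C(C)C)C[C@H](O[Si](C)(C)C(C)(C)C)[C@]2(C)C=C[C@H](C)C1
F5 | step 8 | 2α-(tert-butyldimethylsilyloxy)dauca-4,9-dien-6β-ol | O[C@@H]1C[C@@H](C)C=C[C@@]2(C)[C@@H](O[Si](C)(C)C(C)(C)C)CC(C(C)C)=C12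
F6 | step 8 | 4β,5β-epoxy-2α-(tert-butyldimethylsilyloxy)dauc-9-en-6β-ol | O[C@@H]1C[C@@H](C)C=C[C@@]2(C)[C@@H](O[Si](C)(C)C(C)(C)C)C[C@]3(C(C)C)O[C@]123
F7 | step 5 | methyl (5R,6E,8E)-5-hydroxy-6-methyl-3-oxodeca-6,8-dienoate | COC(=O)CC(=O)C[C@@H](O)/C(C)=C/C=C/C
F8 | step 5 | methyl (5R,6E,8E)-5-(tert-butyldimethylsilyloxy)-6-methyl-3-oxodeca-6,8-dienoate | COC(=O)CC(=O)C[C@@H](O[Si](C)(C)C(C)(C)C)/C(C)=C/C=C/C
F9 | step 5 | methyl (5R,6E,8E)-5-(tert-butyldimethylsilyloxy)-2-diazo-6-methyl-3-oxodeca-6,8-dienoate | COC(=O)C(=[N+]=[N-])C(=O)C[C@@H](O[Si](C)(C)C(C)(C)C)/C(C)=C/C=C/C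
F10 | step 5 | C2 epimer of 8 (silyloxy trans to the cyclopropane CH) | COC(=O)[C@@]12C(=O)C[C@@H](O[Si](C)(C)C(C)(C)C)[C@]1(C)[C@H]2/C=C/C
F11 | step 5 | C2 epimer of 9 (C4 configuration inconsequential) | COC(=O)[C@@]12C(O)(C(C)C)C[C@@H](O[Si](C)(C)C(C)(C)C)[C@]1(C)[C@H]2/C=C/C
F12 | step 5 | C2 epimer of 10 | C=C(OC)[C@@]12C(O)(C(C)C)C[C@@H](O[Si](C)(C)C(C)(C)C)[C@]1(C)[C@H]2/C=C/C
F13 | step 5 | C2 epimer of 11 | COC1=C2C(O)(C(C)C)C[C@@H](O[Si](C)(C)C(C)(C)C)[C@]2(C)C=C[C@H](C)C1
F14 | step 5 | 2β-(tert-butyldimethylsilyloxy)dauca-4,9-dien-6-one | O=C1C[C@@H](C)C=C[C@@]2(C)[C@H](O[Si](C)(C)C(C)(C)C)CC(C(C)C)=C12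
F15 | step 5 | 2β-hydroxydauca-4,9-dien-6-one | O=C1C[C@@H](C)C=C[C@@]2(C)[C@H](O)CC(C(C)C)=C12
F16 | step 5 | 2α-(4-nitrobenzoyloxy)dauca-4,9-dien-6-one | O=C1C[C@@H](C)C=C[C@@]2(C)[C@@H](OC(=O)c3ccc(cc3)[N+](=O)[O-])CC(C(C)C)=C12
F17 | step 5 | 2α-hydroxydauca-4,9-dien-6-one | O=C1C[C@@H](C)C=C[C@@]2(C)[C@@H](O)CC(C(C)C)=C12
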